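The earlier runs and the new flask are calculated on assumed constants; noise was put on by code.

Two runs that give the same percentages can pass for first-order kinetics, but their charges lie close together and each reading scatters by 1.5 percentage points, so their agreement can hide a dependence on charge.

| setting | oak | larch | flask |
|---|---|---|---|
| substrate | 0.029 M | 0.043 M | 0.057 M |
| remark | run made earlier | run made earlier |  |
| time |  |  | 2.5 h |

- oak (time / min: target / %, substrate / %): 10.0: 7, 11; 20.0: 6, 9; 50.0: 12, 7; 120: 18, 10
- larch (time / min: target / %, substrate / %): 30.0: 10, 9; 60.0: 13, 9; 90.0: 17, 9; 120: 17, 11

(standard deviation of a reading: 1.5 percentage points)



- amount of target in the flask at 2.5 h, in percent of the substrate charged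
- amount of substrate in the flask at 2.5 h, in percent of the substrate charged
- amount of dormant form in the flask at 2.5 h, in percent of the substrate charged

In both runs substrate stays flat while target climbs, so this reckoning of mine brackets target. From above, the larch run's rise from its first reading to its last, carried on unslowed to the flask's time, gives 19.3%, although its late readings flatten. From below, suppose that target leaves substrate together with a released group, one for one. The holding ratio (mass-action ratio) is then the charge times the target share squared, over the substrate share; the larch run's last readings put it at 0.0113 M. This is a concentration, and the flask's charge stands above it, so a percentage need not carry over from one charge to another. With substrate flat, the ratio rises while target climbs. Held at that reading in the flask, with substrate at the larch run's last share, it gives a floor of 14.8%, an estimate that carries the scatter of the larch readings.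

The forecast gives target 20%, substrate 9% and dormant form 71%, on the ground that “The two runs agree, so the kinetics look first order”. Its target stands just above the bracket.

The flask gives target 16.3%, substrate 9.16% and dormant form 74.4%, with target inside the bracket. The forecast held within its margins for target, substrate and dormant form.

    substrate ⇌ target + released group (K = 0.0180 M, k = 0.0210 min⁻¹)
    target → over-reaction product (k = 9.70 × 10⁻⁵ min⁻¹)
    substrate ⇌ dormant form (K = 8.10, k = 0.530 min⁻¹)

Left for 25.0 h, this flask still holds target 15.7%. The same holding ratio, taken to a neighbour flask charged with 0.14 M of substrate, gives a floor of 9.42%, and that neighbour stands at target 11.1%.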